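**Remarks**

- Ring positions: ring A is the 2,4,6-trihydroxyphenoxy end. A1 carries the oxygen to ring B; B1, C1, D1 and E1 carry the ether oxygen on the ring A side; B3 carries the oxygen to ring C, C2 the oxygen to ring D, D4 the oxygen to ring E.
- Ring D is taken from 1 rather than from a hydroquinone derived from 2,6-dimethoxy-1,4-benzoquinone, because 1 has the two ring D oxygens differentiated from the start (one free phenol, one latent in a formyl group).
- Compounds 1, 5, 9 and 10 are taken as catalogue chemicals.
- Bookkeeping check: 15 and 17 carry eleven methyl ethers (A 3, B 1, C 3, D 2, E 2); with the two hydroxyls made in the key step these account for all thirteen hydroxyls of 18.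

## Structural features

The target (C30H22O17) is a linear, achiral chain of five benzene rings A–E joined only by four diaryl ether oxygens (A1–O–B1, B3–O–C1, C2–O–D1, D4–O–E1). There is no ring-to-ring C–C bond and no stereocentre, so no stereochemical relationship has to be set. Ring A is a phloroglucinol unit, rings B, D and E are 1,3,4,5-tetraoxygenated, and ring C is 1,2,3,4,5-pentaoxygenated, giving thirteen free hydroxyls in all. The catechol and pyrogallol arrays of rings B, C and E oxidise easily to quinones in air, above all as phenoxides, so the free polyphenol should exist only after the last step. The real difficulty is the four ether bonds: every ether oxygen sits on a carbon with at least one ortho oxygen (A1 and D4 have two, C1 and C2 are vicinal), and all rings are far too electron-rich for direct nucleophilic substitution. The key step uses the fact that the B4 and E4 hydroxyls lie para to the ether oxygens at B1 and E1 (B4 is also ortho to the B3 ether oxygen). A formyl group at B4 or E4 therefore activates fluorides at B1, B3, B5 and at E1, E3, E5, and is afterwards turned into the hydroxyl itself. The same relationship (D1 para to D4, C1 ortho to C2) lets two further formyl groups serve as latent D1 and C1 hydroxyls.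

## Logic of the disconnections

**18 to 17.** The eleven O–CH3 bonds are cut last. Methyl ethers are the smallest groups that survive base, peracid and copper, and a single Lewis acid step removes them. The forward step must cleave eleven ethers without touching the four diaryl ether bonds.

**17 to 15 (through 16).** The B4–O and E4–O bonds are cut and replaced by B4–CHO and E4–CHO. This turns two electron-rich rings into electrophilic benzaldehydes, so that all six oxygen substituents ortho and para to the two formyl carbons can be traced to fluoride displacements. The forward step demands aryl rather than hydride migration at both aldehydes and no oxidation of the rings.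

**15 to 14.** The aryl C–O bonds of the methoxy groups at B5, E3 and E5 are cut back to C–F. Keeping these three positions as fluorides until one late exchange saves a step and keeps rings B and E as reactive as possible during the aryl ether formations. The forward step must exchange three fluorides without displacing the aryloxy groups that sit on the same activated rings.

**14 to 13 and 10.** The E1–O bond is cut. Ring E becomes a second unit of 10, whose para fluoride is the natural site for attack by the hindered D4 phenoxide. The forward step must prefer this para fluoride over the single B5 fluoride inside 13.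

**13 to 12.** The D4 hydroxyl is masked as an acetal. The mask has to survive copper catalysis, peracid, carbonate and fluoride, and must come off without harming an aldehyde or an aryl fluoride.

**12 to 8 and 11.** The B3–O bond is cut. This separates the ring A–B aldehyde 11 from the ring C–D phenol 8, two fragments of similar size. The forward step must stop after one of the two equivalent ortho fluorides of 11 has been displaced.

**11 to 9 and 10.** The B1–O bond is cut. The most hindered and most oxidation-prone phenol, 9, is attached first, to the most reactive fluoride of 10. The forward step requires para over ortho selectivity.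

**8 to 6 (through 7).** The C1–O bond is cut back to C1–CHO. The formyl group of 6 is what makes the preceding ether formation feasible, and its oxidation unveils the C1 hydroxyl as the only free phenol. The demand is again aryl migration, secured by the ortho aryloxy and para methoxy groups.

**6 to 4 and 5.** The C2–O bond is cut. It is the only ether bond that cannot be made by fluoride displacement, because ring C has no activating group para or ortho to a fluoride in the right place. A copper-mediated coupling of the unhindered phenol 4 with the ortho-formyl bromide 5 is required.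

**4 to 2 (through 3) and 1.** The D1–O bond is cut back to the formyl group of 2, and the acetal of 2 is removed to give 1. Compound 1 already has the hindered D4 hydroxyl free for protection and a formyl group exactly where the D1 oxygen is needed, so ring D is differentiated in two steps.

## Other disconnections considered

**Alternative 1:** The cut is through the D2–D3 and D1–D6 bonds, so ring D is made from carbon fragments. In the forward sense the cyclobutenone A1 is heated with the silyloxyacetylene A2 (Danheiser benzannulation). Electrocyclic opening gives a vinylketene, [2+2] addition to the alkyne and a second opening give a dienylketene, and 6π closure with tautomerisation gives the phenol A3.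
- In its favour: the positions of all four ring D oxygens follow from the polarity of the ketene–alkyne addition. The hindered D4–O–E1 ether is already present in A1 and needs no substitution on an arene. The three ring D oxygens emerge differentiated (free D3 hydroxyl, D5 ethyl ether, D1 silyl ether).
- Against it here: it delivers only the two-ring fragment D–E. The D3 hydroxyl must be capped and D1 unmasked, and the three remaining ether bonds still need the chemistry of steps 3 to 9. A1 and A2 are moisture-sensitive and each takes several steps to prepare. The ring it builds can simply be bought as 1.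
- Comparison: on regiochemical certainty for ring D this alternative is the better plan, since it has no para versus ortho question as in steps 5 and 8. On stereochemistry the two are equal, as there is none. Because ring E enters as a trimethoxyphenyl group, no oxidation is needed at E4, which is a small advantage. On step economy it is clearly worse: about five steps for D–E against three in the chosen plan (steps 1, 2 and 8).

**Alternative 2:** The cut is through the A2–A3 and A5–A6 bonds, so ring A is assembled last in the manner of a triketide. Under NaOMe the aryloxymalonate A4 acylates both α-carbons of dimethyl 3-oxopentanedioate A5 (two Claisen condensations, the second one ring-closing), and enolisation gives the trihydroxyisophthalate A6.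
- In its favour: ring A appears with its hydroxyls already free. The oxidation-prone phenol 9 is never handled. The A1–O bond comes from simple O-alkylation of a phenol with a halomalonate rather than from an arylation.
- Against it here: the whole B–C–D–E phenol must be made first, with a free B1 hydroxyl that the fluoride-displacement logic does not supply directly. The annulation is then run on the most valuable intermediate. NaOMe converts A4 into a stabilised enolate that is a poor acyl donor, and A5 self-condenses readily. A6 still needs ester hydrolysis and double decarboxylation before the global demethylation.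
- Comparison: both plans form two skeletal bonds in the key step, C–C here and C–O in the chosen plan. This alternative is the better one for unambiguous oxygen placement on ring A and for avoiding deprotection of that ring. It is weaker in convergence and in mechanistic risk, and it costs at least three operations for ring A against one (step 5).

**Alternative 3:** The cut is the C1–C6 bond, so ring C is grown onto ring D from a four-membered ring. Thermolysis of the cyclobutenone A7 (racemic at its quaternary carbon, which is lost) opens it to a dienylketene with the methoxy group turning outward and the methoxyvinyl group inward. 6π closure and tautomerisation give the phenol A8 (Moore rearrangement).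
- In its favour: all five oxygens of the most substituted ring come from a squaric ester and an enol ether. The C2–O–D1 bond arises by addition–elimination of a phenoxide on a squaric ester, which is far easier than the hindered coupling of step 3. A8 has the C1 hydroxyl free and unique, the exact counterpart of 8, and could be taken on with 11 as in step 6.
- Against it here: the D–E phenol must be made first, so the D4–O–E1 ether has to be formed without a formyl group at E4 that survives to the end. The vinyl anion must choose correctly between the two vinylogous ester carbonyls of an aryloxy methoxy squarate. An organolithium reagent, O-methylation of a tertiary alkoxide and a thermolysis add up to about four steps for ring C, against two (steps 3 and 4).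
- Comparison: for the hardest ring this alternative is structurally the better solution, and it is equal to the chosen plan in how ring B is then attached. The pericyclic cascade is reliable once A7 is in hand. The chosen plan is shorter by two to four steps and uses one reaction type, formyl-activated substitution followed by oxidation, for four of the five rings.

Key step: step 10

## Route

Step 1
Reactants: 1 syringaldehyde (4-hydroxy-3,5-dimethoxybenzaldehyde)
Product: 2 3,5-dimethoxy-4-(methoxymethoxy)benzaldehyde
Conditions: MOMCl, iPr2NEt, CH2Cl2, 0 °C → rt
Reagents that add atoms: MOMCl (chloromethyl methyl ether), COCCl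
Why: Williamson-type O-alkylation of the acidic, doubly ortho-substituted phenol with an α-chloro ether is routine; the MOM acetal is chosen because it withstands peracid, carbonate at 90 °C and fluoride, and later comes off with acid beside an aryl aldehyde and an aryl fluoride.

Step 2
Reactants: 2 3,5-dimethoxy-4-(methoxymethoxy)benzaldehyde
Product: 4 3,5-dimethoxy-4-(methoxymethoxy)phenol, via ring D aryl formate 3 (not isolated)
Conditions: mCPBA, CH2Cl2, 0 °C → rt; aq. Na2SO3 wash; then K2CO3 (cat.), MeOH, 0 °C
Reagents that add atoms: mCPBA (3-chloroperoxybenzoic acid), OOC(=O)c1cccc(Cl)c1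
Why: Baeyer–Villiger (Dakin-type) oxidation: the peracid adds to the formyl group and the aryl group, made electron-rich by its para oxygen, migrates in preference to hydride; catalytic carbonate in methanol transesterifies the formate and frees the unhindered D1 hydroxyl while D4 stays protected.

Step 3
Reactants: 4 3,5-dimethoxy-4-(methoxymethoxy)phenol; 5 2-bromo-3,4,5-trimethoxybenzaldehyde
Product: 6 2-[3,5-dimethoxy-4-(methoxymethoxy)phenoxy]-3,4,5-trimethoxybenzaldehyde
Conditions: CuI (10 mol %), N,N-dimethylglycine (30 mol %), Cs2CO3, 1,4-dioxane, 90 °C, argon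
Reagents that add atoms: none
Why: Ullmann diaryl ether synthesis between an unhindered electron-rich phenoxide and an aryl bromide activated by its ortho formyl group, which polarises the C–Br bond and can coordinate copper; the amino acid ligand keeps the monovalent copper soluble at a temperature that the aldehyde and the acetal tolerate.

Step 4
Reactants: 6 2-[3,5-dimethoxy-4-(methoxymethoxy)phenoxy]-3,4,5-trimethoxybenzaldehyde
Product: 8 2-[3,5-dimethoxy-4-(methoxymethoxy)phenoxy]-3,4,5-trimethoxyphenol, via ring C–D aryl formate 7 (not isolated)
Conditions: mCPBA, CH2Cl2, 0 °C → rt; aq. Na2SO3 wash; then K2CO3 (cat.), MeOH, 0 °C, argon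
Reagents that add atoms: mCPBA (3-chloroperoxybenzoic acid), OOC(=O)c1cccc(Cl)c1
Why: Second Baeyer–Villiger (Dakin-type) oxidation: C1 has an ortho aryloxy and a para methoxy group, so aryl migration is favoured; methanolysis of the formate leaves the C1 phenol as the only free hydroxyl of the differentially protected ring C–D bisphenol.

Step 5
Reactants: 9 2,4,6-trimethoxyphenol; 10 2,4,6-trifluorobenzaldehyde
Product: 11 2,6-difluoro-4-(2,4,6-trimethoxyphenoxy)benzaldehyde
Conditions: K2CO3, DMF, 0 °C → rt, argon (10 in slight excess)
Reagents that add atoms: none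
Why: Nucleophilic aromatic substitution (addition–elimination through a Meisenheimer complex) at the fluoride para to the formyl group; the 2,6-disubstituted phenoxide should prefer the unhindered para position over the two positions next to the carbonyl, and the aryloxy donor that enters slows a second substitution.

Step 6
Reactants: 8 2-[3,5-dimethoxy-4-(methoxymethoxy)phenoxy]-3,4,5-trimethoxyphenol; 11 2,6-difluoro-4-(2,4,6-trimethoxyphenoxy)benzaldehyde
Product: 12 2-fluoro-6-{2-[3,5-dimethoxy-4-(methoxymethoxy)phenoxy]-3,4,5-trimethoxyphenoxy}-4-(2,4,6-trimethoxyphenoxy)benzaldehyde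
Conditions: Cs2CO3, DMF, 70 °C, argon
Reagents that add atoms: none
Why: Nucleophilic aromatic substitution at one of the two equivalent fluorides ortho to the formyl group, the only activated positions left; once the first aryloxy group is in, the ring is more electron-rich and more hindered, which should stop the reaction at mono-substitution and keep the B5 fluoride.

Step 7
Reactants: 12 2-fluoro-6-{2-[3,5-dimethoxy-4-(methoxymethoxy)phenoxy]-3,4,5-trimethoxyphenoxy}-4-(2,4,6-trimethoxyphenoxy)benzaldehyde
Product: 13 2-fluoro-6-[2-(4-hydroxy-3,5-dimethoxyphenoxy)-3,4,5-trimethoxyphenoxy]-4-(2,4,6-trimethoxyphenoxy)benzaldehyde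
Conditions: HCl (cat., 1.25 M in MeOH), THF, 40 °C; then 1 M aq. HCl, rt
Reagents that add atoms: none
Why: Acid-catalysed acetal cleavage (methanolysis of the MOM ether); methanol intercepts the methoxymethyl cation as dimethoxymethane before it can alkylate the nucleophilic ring A, and the aqueous acid finish returns any dimethyl acetal of the aldehyde, while aryl fluoride, aldehyde and diaryl ethers are inert to dilute acid.

Step 8
Reactants: 13 2-fluoro-6-[2-(4-hydroxy-3,5-dimethoxyphenoxy)-3,4,5-trimethoxyphenoxy]-4-(2,4,6-trimethoxyphenoxy)benzaldehyde; 10 2,4,6-trifluorobenzaldehyde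
Product: 14 2-{2-[4-(3,5-difluoro-4-formylphenoxy)-3,5-dimethoxyphenoxy]-3,4,5-trimethoxyphenoxy}-6-fluoro-4-(2,4,6-trimethoxyphenoxy)benzaldehyde
Conditions: K2CO3, 10 (2 equiv), DMF, rt, argon
Reagents that add atoms: none
Why: Nucleophilic aromatic substitution of the para fluoride of a second unit of 10 by the doubly ortho-substituted D4 phenoxide; this fluoride is far more electrophilic and accessible than the single B5 fluoride of 13, which sits on a ring with two aryloxy donors, so an excess of 10 at room temperature should suppress self-condensation.

Step 9
Reactants: 14 2-{2-[4-(3,5-difluoro-4-formylphenoxy)-3,5-dimethoxyphenoxy]-3,4,5-trimethoxyphenoxy}-6-fluoro-4-(2,4,6-trimethoxyphenoxy)benzaldehyde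
Product: 15 2-{2-[4-(4-formyl-3,5-dimethoxyphenoxy)-3,5-dimethoxyphenoxy]-3,4,5-trimethoxyphenoxy}-6-methoxy-4-(2,4,6-trimethoxyphenoxy)benzaldehyde (the B4,E4-dialdehyde)
Conditions: NaOMe (excess), MeOH/THF, 65 °C
Reagents that add atoms: sodium methoxide, C[O-].[Na+]
Why: Threefold nucleophilic aromatic substitution of the fluorides ortho to the two formyl groups (B5, E3, E5) by methoxide; in this addition-controlled mechanism fluoride is a far better leaving group than aryloxide, so attack at the C–F carbons should outrun ether exchange, and reversible hemiacetal formation at the aldehydes does no harm.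

Step 10
Reactants: 15 the B4,E4-dialdehyde
Product: 17 2-{2-[4-(4-hydroxy-3,5-dimethoxyphenoxy)-3,5-dimethoxyphenoxy]-3,4,5-trimethoxyphenoxy}-6-methoxy-4-(2,4,6-trimethoxyphenoxy)phenol (undeca-O-methyl ether of the target with free B4 and E4 hydroxyls), via B4,E4-bis(formate) 16 (not isolated)
Conditions: mCPBA (2.4 equiv), CH2Cl2, 0 °C → rt; aq. Na2SO3 wash; then K2CO3 (cat.), MeOH, 0 °C, argon
Reagents that add atoms: mCPBA (3-chloroperoxybenzoic acid), OOC(=O)c1cccc(Cl)c1
Why: The peracid adds to each formyl carbon to give a peroxy hemiacetal (Criegee intermediate), the aryl group shifts from carbon to the proximal oxygen with loss of 3-chlorobenzoate, and the two aryl formates of 16 are cleaved by methanolysis after the excess oxidant has been destroyed, so the B4–O and E4–O bonds form in one operation. The closest known reaction type is the Dakin (Baeyer–Villiger) oxidation of ortho- and para-alkoxybenzaldehydes to phenols, as with 2,6-dimethoxy- and 2,4,6-trimethoxybenzaldehydes. No ring is closed and no stereocentre is created. The first selectivity needed is aryl over hydride migration at both aldehydes: B4 is flanked by the B3 aryloxy and B5 methoxy groups and E4 by the E3 and E5 methoxy groups, each with a further oxygen para (B1, E1), so the migrating carbon is strongly electron-rich and aryl migration should be much faster than the hydride shift that leads to carboxylic acids. The second is chemoselectivity for the carbonyl groups over the electron-rich rings; it rests on the faster addition of a peracid to an aldehyde than to an arene at 0 °C, on a small excess of oxidant, and on the new phenolic oxygens staying acylated as formates until the peracid has been reduced. The formyl groups, which made rings B and E electrophilic enough for six fluoride displacements, thus end as the two hydroxyls that sit para to the B1 and E1 ether oxygens.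

Step 11
Reactants: 17 the undeca-O-methyl ether with free B4 and E4 hydroxyls
Product: 18 CNP0228612.0, 2-[3-[2-[3,5-dihydroxy-4-(3,4,5-trihydroxyphenoxy)phenoxy]-3,4,5-trihydroxyphenoxy]-4,5-dihydroxyphenoxy]benzene-1,3,5-triol
Conditions: BBr3 (excess), CH2Cl2, −78 °C → rt; then H2O, 0 °C, argon
Reagents that add atoms: none
Why: Lewis acid-mediated cleavage of the eleven aryl methyl ethers (boron–ether adduct, bromide attack on methyl, hydrolysis of the aryl borates); the diaryl ether C–O bonds have no carbon open to SN2 attack and should survive, and more than one equivalent of BBr3 per oxygen is used because every ether oxygen binds boron.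

## Compound list

1 | syringaldehyde (4-hydroxy-3,5-dimethoxybenzaldehyde) | COc1cc(C=O)cc(OC)c1O | starting material
2 | 3,5-dimethoxy-4-(methoxymethoxy)benzaldehyde | COCOc1c(OC)cc(C=O)cc1OC | intermediate
3 | 3,5-dimethoxy-4-(methoxymethoxy)phenyl formate (ring D aryl formate) | COCOc1c(OC)cc(OC=O)cc1OC | intermediate
4 | 3,5-dimethoxy-4-(methoxymethoxy)phenol | COCOc1c(OC)cc(O)cc1OC | intermediate
5 | 2-bromo-3,4,5-trimethoxybenzaldehyde | O=Cc1cc(OC)c(OC)c(OC)c1Br | starting material
6 | 2-[3,5-dimethoxy-4-(methoxymethoxy)phenoxy]-3,4,5-trimethoxybenzaldehyde | O=Cc1cc(OC)c(OC)c(OC)c1Oc1cc(OC)c(OCOC)c(OC)c1 | intermediate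
7 | 2-[3,5-dimethoxy-4-(methoxymethoxy)phenoxy]-3,4,5-trimethoxyphenyl formate (ring C–D aryl formate) | O=COc1cc(OC)c(OC)c(OC)c1Oc1cc(OC)c(OCOC)c(OC)c1 | intermediate
8 | 2-[3,5-dimethoxy-4-(methoxymethoxy)phenoxy]-3,4,5-trimethoxyphenol | Oc1cc(OC)c(OC)c(OC)c1Oc1cc(OC)c(OCOC)c(OC)c1 | intermediate
9 | 2,4,6-trimethoxyphenol | COc1cc(OC)c(O)c(OC)c1 | starting material
10 | 2,4,6-trifluorobenzaldehyde | O=Cc1c(F)cc(F)cc1F | starting material
11 | 2,6-difluoro-4-(2,4,6-trimethoxyphenoxy)benzaldehyde | COc1cc(OC)c(Oc2cc(F)c(C=O)c(F)c2)c(OC)c1 | intermediate
12 | 2-fluoro-6-{2-[3,5-dimethoxy-4-(methoxymethoxy)phenoxy]-3,4,5-trimethoxyphenoxy}-4-(2,4,6-trimethoxyphenoxy)benzaldehyde | COc1cc(OC)c(Oc2cc(F)c(C=O)c(Oc3cc(OC)c(OC)c(OC)c3Oc3cc(OC)c(OCOC)c(OC)c3)c2)c(OC)c1 | intermediate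
13 | 2-fluoro-6-[2-(4-hydroxy-3,5-dimethoxyphenoxy)-3,4,5-trimethoxyphenoxy]-4-(2,4,6-trimethoxyphenoxy)benzaldehyde | COc1cc(OC)c(Oc2cc(F)c(C=O)c(Oc3cc(OC)c(OC)c(OC)c3Oc3cc(OC)c(O)c(OC)c3)c2)c(OC)c1 | intermediate
14 | 2-{2-[4-(3,5-difluoro-4-formylphenoxy)-3,5-dimethoxyphenoxy]-3,4,5-trimethoxyphenoxy}-6-fluoro-4-(2,4,6-trimethoxyphenoxy)benzaldehyde | COc1cc(OC)c(Oc2cc(F)c(C=O)c(Oc3cc(OC)c(OC)c(OC)c3Oc3cc(OC)c(Oc4cc(F)c(C=O)c(F)c4)c(OC)c3)c2)c(OC)c1 | intermediate
15 | 2-{2-[4-(4-formyl-3,5-dimethoxyphenoxy)-3,5-dimethoxyphenoxy]-3,4,5-trimethoxyphenoxy}-6-methoxy-4-(2,4,6-trimethoxyphenoxy)benzaldehyde (B4,E4-dialdehyde) | COc1cc(OC)c(Oc2cc(OC)c(C=O)c(Oc3cc(OC)c(OC)c(OC)c3Oc3cc(OC)c(Oc4cc(OC)c(C=O)c(OC)c4)c(OC)c3)c2)c(OC)c1 | intermediate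
16 | B4,E4-bis(formate) of 17 | COc1cc(OC)c(Oc2cc(OC)c(OC=O)c(Oc3cc(OC)c(OC)c(OC)c3Oc3cc(OC)c(Oc4cc(OC)c(OC=O)c(OC)c4)c(OC)c3)c2)c(OC)c1 | intermediate
17 | 2-{2-[4-(4-hydroxy-3,5-dimethoxyphenoxy)-3,5-dimethoxyphenoxy]-3,4,5-trimethoxyphenoxy}-6-methoxy-4-(2,4,6-trimethoxyphenoxy)phenol | COc1cc(OC)c(Oc2cc(OC)c(O)c(Oc3cc(OC)c(OC)c(OC)c3Oc3cc(OC)c(Oc4cc(OC)c(O)c(OC)c4)c(OC)c3)c2)c(OC)c1 | intermediate
18 | CNP0228612.0, 2-[3-[2-[3,5-dihydroxy-4-(3,4,5-trihydroxyphenoxy)phenoxy]-3,4,5-trihydroxyphenoxy]-4,5-dihydroxyphenoxy]benzene-1,3,5-triol | Oc1cc(O)c(Oc2cc(O)c(O)c(Oc3cc(O)c(O)c(O)c3Oc3cc(O)c(Oc4cc(O)c(O)c(O)c4)c(O)c3)c2)c(O)c1 | target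

## Step count and risk

Total step count: 11. Longest linear sequence: 10 steps (steps 1–4 and 6–11, from 1); step 5 is the only branch.

**Step 10 (key step).** The oxidation may go astray in two ways. Hydride instead of aryl migration could occur at the more crowded B4 aldehyde, which would lead to carboxylic acids. The peracid could also hydroxylate the very electron-rich ring A or oxidise the new hydroxyls further once they are unmasked. The fallback sets out from 15 and returns at 17:
- Grignard addition of MeMgBr (THF, 0 °C) to both formyl groups should give the bis(1-hydroxyethyl) compound F1, a mixture of stereoisomers whose new centres are removed in the next operation.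
- MnO2 in CH2Cl2 should oxidise F1 to the bis(acetyl) compound F2.
- Baeyer–Villiger oxidation (mCPBA, cat. CF3CO2H, CH2Cl2) should give the bis(acetate) F3, and methanolysis (K2CO3, MeOH) then gives 17.

A methyl ketone has no hydride to migrate, and methyl is a far poorer migrating group than an electron-rich aryl group, so the site of oxygen insertion is no longer in question. The acetates can also be purified before the phenols are released.

**Step 9.** Exchange at the deactivated B5 fluoride may stall. Under the forcing then needed, methoxide may displace aryloxide from the activated positions B1, B3 and E1, or hydride transfer between aldehyde molecules may set in. The fallback stages the exchange; it sets out from 12 and returns at 15, at the cost of one extra step: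
- NaOMe (MeOH/THF, 65 °C) on 12, which has only one aldehyde and one fluoride, should give the B5 methoxy compound F4.
- Methanolic HCl as in step 7 should give the D4 phenol F5.
- Substitution on 10 as in step 8 should give the ring E difluoride F6.
- NaOMe at lower temperature should exchange the two more reactive ring E fluorides of F6 and give 15.

This also removes the competition between internal and external fluorides in step 8.

**Step 3.** Substitution at a bromide flanked by a formyl and a methoxy group may be slow, and at the temperature required reductive loss of bromine or base-induced degradation of the aldehyde may take over. The fallback uses a carboxylate to direct the copper; it sets out from 5 and returns at 6: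
- Pinnick oxidation (NaClO2, NaH2PO4, 2-methyl-2-butene, t-BuOH/H2O) should give 2-bromo-3,4,5-trimethoxybenzoic acid F7.
- Ullmann condensation of its potassium salt with 4 (CuI cat., K2CO3, DMF, 110 °C), a reliable reaction of ortho-halobenzoates, should give the 2-aryloxybenzoic acid F8.
- BH3·THF should reduce F8 to the benzyl alcohol F9, and MnO2 in CH2Cl2 should oxidise F9 to 6.

**Step 11.** Cleavage of all eleven methyl ethers may be incomplete if partly demethylated borates precipitate. The free polyphenol may also oxidise in air during work-up and chromatography. The fallback isolates the product through a stable derivative; it sets out from 17 and returns at 18: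
- 17 is demethylated as in step 11.
- The crude mixture is acetylated at once (Ac2O, pyridine) to the tridecaacetate F10, which is stable to air and can be purified on silica.
- Acid methanolysis (HCl in MeOH, argon) then releases 18 without passing through phenoxides.

## Further compounds

F1 | step 10 | bis(1-hydroxyethyl) analogue of 15 (both formyl groups converted to CH(OH)CH3; mixture of stereoisomers) | COc1cc(OC)c(Oc2cc(OC)c(C(C)O)c(Oc3cc(OC)c(OC)c(OC)c3Oc3cc(OC)c(Oc4cc(OC)c(C(C)O)c(OC)c4)c(OC)c3)c2)c(OC)c1
F2 | step 10 | bis(acetyl) analogue of 15 (B4 and E4 acetyl groups) | COc1cc(OC)c(Oc2cc(OC)c(C(C)=O)c(Oc3cc(OC)c(OC)c(OC)c3Oc3cc(OC)c(Oc4cc(OC)c(C(C)=O)c(OC)c4)c(OC)c3)c2)c(OC)c1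
F3 | step 10 | B4,E4-bis(acetate) of 17 | COc1cc(OC)c(Oc2cc(OC)c(OC(C)=O)c(Oc3cc(OC)c(OC)c(OC)c3Oc3cc(OC)c(Oc4cc(OC)c(OC(C)=O)c(OC)c4)c(OC)c3)c2)c(OC)c1
F4 | step 9 | 2-methoxy-6-{2-[3,5-dimethoxy-4-(methoxymethoxy)phenoxy]-3,4,5-trimethoxyphenoxy}-4-(2,4,6-trimethoxyphenoxy)benzaldehyde | COc1cc(OC)c(Oc2cc(OC)c(C=O)c(Oc3cc(OC)c(OC)c(OC)c3Oc3cc(OC)c(OCOC)c(OC)c3)c2)c(OC)c1
F5 | step 9 | 2-methoxy-6-[2-(4-hydroxy-3,5-dimethoxyphenoxy)-3,4,5-trimethoxyphenoxy]-4-(2,4,6-trimethoxyphenoxy)benzaldehyde | COc1cc(OC)c(Oc2cc(OC)c(C=O)c(Oc3cc(OC)c(OC)c(OC)c3Oc3cc(OC)c(O)c(OC)c3)c2)c(OC)c1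
F6 | step 9 | 2-{2-[4-(3,5-difluoro-4-formylphenoxy)-3,5-dimethoxyphenoxy]-3,4,5-trimethoxyphenoxy}-6-methoxy-4-(2,4,6-trimethoxyphenoxy)benzaldehyde | COc1cc(OC)c(Oc2cc(OC)c(C=O)c(Oc3cc(OC)c(OC)c(OC)c3Oc3cc(OC)c(Oc4cc(F)c(C=O)c(F)c4)c(OC)c3)c2)c(OC)c1
F7 | step 3 | 2-bromo-3,4,5-trimethoxybenzoic acid | OC(=O)c1cc(OC)c(OC)c(OC)c1Br
F8 | step 3 | 2-[3,5-dimethoxy-4-(methoxymethoxy)phenoxy]-3,4,5-trimethoxybenzoic acid | OC(=O)c1cc(OC)c(OC)c(OC)c1Oc1cc(OC)c(OCOC)c(OC)c1
F9 | step 3 | {2-[3,5-dimethoxy-4-(methoxymethoxy)phenoxy]-3,4,5-trimethoxyphenyl}methanol | OCc1cc(OC)c(OC)c(OC)c1Oc1cc(OC)c(OCOC)c(OC)c1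
F10 | step 11 | tridecaacetate of 18 | CC(=O)Oc1cc(OC(C)=O)c(Oc2cc(OC(C)=O)c(OC(C)=O)c(Oc3cc(OC(C)=O)c(OC(C)=O)c(OC(C)=O)c3Oc3cc(OC(C)=O)c(Oc4cc(OC(C)=O)c(OC(C)=O)c(OC(C)=O)c4)c(OC(C)=O)c3)c2)c(OC(C)=O)c1
A1 | alternative 1 | 4-(3,4,5-trimethoxyphenoxy)-3-ethoxycyclobut-2-en-1-one (racemic) | O=C1C=C(OCC)C1Oc1cc(OC)c(OC)c(OC)c1
A2 | alternative 1 | (triisopropylsilyloxy)acetylene | C#CO[Si](C(C)C)(C(C)C)C(C)C
A3 | alternative 1 | 3-ethoxy-2-(3,4,5-trimethoxyphenoxy)-5-(triisopropylsilyloxy)phenol | CCOc1cc(O[Si](C(C)C)(C(C)C)C(C)C)cc(O)c1Oc1cc(OC)c(OC)c(OC)c1
A4 | alternative 2 | dimethyl 2-{3-[2-[3,5-dimethoxy-4-(3,4,5-trimethoxyphenoxy)phenoxy]-3,4,5-trimethoxyphenoxy]-4,5-dimethoxyphenoxy}propanedioate | COC(=O)C(Oc1cc(OC)c(OC)c(Oc2cc(OC)c(OC)c(OC)c2Oc2cc(OC)c(Oc3cc(OC)c(OC)c(OC)c3)c(OC)c2)c1)C(=O)OC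
A5 | alternative 2 | dimethyl 3-oxopentanedioate | COC(=O)CC(=O)CC(=O)OC
A6 | alternative 2 | dimethyl 2,4,6-trihydroxy-5-(ring B–C–D–E aryloxy)isophthalate | COC(=O)c1c(O)c(C(=O)OC)c(O)c(Oc2cc(OC)c(OC)c(Oc3cc(OC)c(OC)c(OC)c3Oc3cc(OC)c(Oc4cc(OC)c(OC)c(OC)c4)c(OC)c3)c2)c1O
A7 | alternative 3 | 2-[3,5-dimethoxy-4-(3,4,5-trimethoxyphenoxy)phenoxy]-3,4-dimethoxy-4-(1-methoxyethenyl)cyclobut-2-en-1-one (racemic) | O=C1C(Oc2cc(OC)c(Oc3cc(OC)c(OC)c(OC)c3)c(OC)c2)=C(OC)C1(OC)C(OC)=C
A8 | alternative 3 | 2-[3,5-dimethoxy-4-(3,4,5-trimethoxyphenoxy)phenoxy]-3,4,5-trimethoxyphenol | Oc1cc(OC)c(OC)c(OC)c1Oc1cc(OC)c(Oc2cc(OC)c(OC)c(OC)c2)c(OC)c1
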